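**Plan**
1. Cuts: the acyl groups on O8 and O9, the C11=C13 methylene, the lactone bond O6–C12 and the epoxide oxygen are removed first. The ten-membered ring is then opened at C5–C6. The chain is cut at C7–C8 (aldol), C9–O (enolate oxidation) and C1=C10 (olefination).
2. Enabling feature: in the ten-membered carbocycle, C6 is a carbinol carbon bonded directly to the C4–C5 oxirane, which makes it an epoxidised (E)-allylic alcohol. A C5 alkenyl metal can therefore add to a C6 aldehyde, and the new hydroxyl then steers the epoxidation. The C1=C10 enoate holds C2 and C9 cis and pre-folds the chain.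
3. Chain assembly: an iodoalkenal (C1–C5, C15) is joined to a phosphonosuccinyl imide (C8–C10, C14). This gives the C8 aldehyde, which undergoes an aldol with a pent-4-enoyl thiazolidinethione (C6, C7, C11, C12) to reach the C6 aldehyde.
4. Rings: the carbocycle forms in step 14, the oxirane in step 15 and the γ-lactone in steps 16 and 17. C13 and the two esters follow.
5. Stereochemistry: C9 comes from auxiliary-controlled enolate hydroxylation and C7/C8 from an auxiliary-controlled syn aldol. C6 comes from Felkin–Anh addition next to C7, and C4/C5 from oxygen delivery by the C6 hydroxyl. The alkene geometries come from syn carboalumination and from the olefination.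

Key step: step 14

Remark: labels C1–C15 are the germacrane labels of the target. CIP descriptors change along the route where substituent ranks change, although no centre is inverted.
Remark: the C7 acetate arm is carried as an allyl group (C11, C12 and one extra carbon). A succinate ester would lactonise onto O8 after the aldol and onto O6 after ring closure, and the second event would remove the directing hydroxyl.
Assumption: compounds 1, 5, 6, 9, 18 and 19, the Davis oxaziridine and Eschenmoser's salt are taken as purchasable.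

**Step 1**
Reactants: 1 pent-4-yn-1-ol
Product: 3 (4E)-5-iodo-4-methylpent-4-en-1-ol, via alkenylalane 2 (not isolated)
Conditions: AlMe3 (3 equiv), Cp2ZrCl2 (0.25 equiv), CH2Cl2, 0 °C to rt; then I2, THF, −30 °C; aq. potassium sodium tartrate
Reagents that add atoms: trimethylaluminium C[Al](C)C; iodine [I][I]
Why: Negishi carboalumination adds methyl and aluminium syn across the terminal alkyne with methyl on the internal carbon, and iodinolysis of the C–Al bond goes with retention, so the (E)-iodoalkene that becomes C4=C5 should result.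

**Step 2**
Reactants: 3 (4E)-5-iodo-4-methylpent-4-en-1-ol
Product: 4 (4E)-5-iodo-4-methylpent-4-enal
Conditions: TEMPO (0.1 equiv), PhI(OAc)2 (1.1 equiv), CH2Cl2, rt
Reagents that add atoms: none
Why: The oxoammonium (TEMPO) oxidation of a primary alcohol stops at the aldehyde and leaves the alkenyl iodide untouched.

**Step 3**
Reactants: 5 (4R)-4-benzyl-1,3-oxazolidin-2-one; 6 bromoacetyl bromide
Product: 8 (4R)-4-benzyl-3-(bromoacetyl)-1,3-oxazolidin-2-one, via lithium oxazolidinide 7 (not isolated)
Conditions: n-BuLi, THF, −78 °C; then 6, −78 to 0 °C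
Reagents that add atoms: none
Why: In this N-acylation the lithiated oxazolidinone attacks the acid bromide faster than it displaces the α-bromide at low temperature.

**Step 4**
Reactants: 9 trimethyl phosphonoacetate; 8 (4R)-4-benzyl-3-(bromoacetyl)-1,3-oxazolidin-2-one
Product: 11 methyl 4-[(4R)-4-benzyl-2-oxo-1,3-oxazolidin-3-yl]-2-(dimethoxyphosphoryl)-4-oxobutanoate (epimers at the phosphonate carbon), via sodium phosphonate carbanion 10 (not isolated)
Conditions: NaH, THF, 0 °C; then 8, 0 °C to rt (9 in slight excess)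
Reagents that add atoms: none
Why: SN2 alkylation of the stabilised phosphonoacetate carbanion by the activated α-bromo imide gives a phosphonosuccinate-type reagent, and the slight excess of 9 suppresses double alkylation.

**Step 5**
Reactants: 4 (4E)-5-iodo-4-methylpent-4-enal; 11 phosphonosuccinyl imide
Product: 12 methyl (2E,6E)-2-{2-[(4R)-4-benzyl-2-oxo-1,3-oxazolidin-3-yl]-2-oxoethyl}-7-iodo-6-methylhepta-2,6-dienoate
Conditions: LiCl, DBU, MeCN, 0 °C to rt
Reagents that add atoms: none
Why: The Horner–Wadsworth–Emmons olefination under Masamune–Roush conditions is reversible at the addition stage, so the alkene with C2 trans to the ester and cis to C9 should prevail, and the mild amine base spares the imide.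

**Step 6**
Reactants: 12 alkylidene succinyl imide
Product: 14 methyl (2E,6E)-2-{(1R)-2-[(4R)-4-benzyl-2-oxo-1,3-oxazolidin-3-yl]-1-hydroxy-2-oxoethyl}-7-iodo-6-methylhepta-2,6-dienoate (9R), via sodium enolate 13 (not isolated)
Conditions: NaN(SiMe3)2, THF, −78 °C; 2-(benzenesulfonyl)-3-phenyloxaziridine, −78 °C; AcOH quench at −78 °C
Reagents that add atoms: 2-(benzenesulfonyl)-3-phenyloxaziridine O=S(=O)(c1ccccc1)N1OC1c1ccccc1
Why: In this Evans-type enolate hydroxylation the chelated sodium (Z)-enolate meets the Davis oxaziridine at C9 on the face away from the benzyl group, which sets 9R, and C1 cannot compete as a nucleophilic site because the ester deactivates it.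

**Step 7**
Reactants: 14 α-hydroxy imide
Product: 15 methyl (2E,6E)-2-{(1R)-1-hydroxy-2-[methoxy(methyl)amino]-2-oxoethyl}-7-iodo-6-methylhepta-2,6-dienoate
Conditions: MeNH(OMe)·HCl, AlMe3, CH2Cl2, −10 to 0 °C
Reagents that add atoms: N,O-dimethylhydroxylamine hydrochloride CNOC.Cl
Why: The aluminium-amide transamination (Weinreb amide formation) is guided by the C9 alkoxide to the much more electrophilic exocyclic imide carbonyl, so the conjugated methyl ester should stay intact and the auxiliary is returned.

**Step 8**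
Reactants: 15 α-hydroxy Weinreb amide
Product: 16 methyl (2E,6E)-2-{(1R)-1-(tert-butyldimethylsilyloxy)-2-[methoxy(methyl)amino]-2-oxoethyl}-7-iodo-6-methylhepta-2,6-dienoate
Conditions: TBSOTf, 2,6-lutidine, CH2Cl2, 0 °C
Reagents that add atoms: tert-butyldimethylsilyl triflate CC(C)(C)[Si](C)(C)OS(=O)(=O)C(F)(F)F
Why: Silylation with the silyl triflate and a hindered pyridine base protects O9 without touching the stereocentre.

**Step 9**
Reactants: 16 silylated Weinreb amide
Product: 17 methyl (2E,6E)-2-[(1R)-1-(tert-butyldimethylsilyloxy)-2-oxoethyl]-7-iodo-6-methylhepta-2,6-dienoate (C8 aldehyde)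
Conditions: i-Bu2AlH (1.1 equiv), THF, −78 °C; aq. potassium sodium tartrate; used without delay
Reagents that add atoms: none
Why: In this partial reduction the Weinreb amide binds aluminium and forms a stable chelate that collapses to the aldehyde only on work-up, and it should react before the hindered α-branched enoate when hydride is limited at low temperature.

**Step 10**
Reactants: 18 (4R)-4-benzyl-1,3-thiazolidine-2-thione; 19 pent-4-enoyl chloride
Product: 20 1-[(4R)-4-benzyl-2-thioxo-1,3-thiazolidin-3-yl]pent-4-en-1-one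
Conditions: Et3N, DMAP (cat.), CH2Cl2, 0 °C to rt
Reagents that add atoms: none
Why: N-Acylation of the acidic thiazolidinethione by an acid chloride with an amine base is routine.

**Step 11**
Reactants: 20 N-pent-4-enoyl thiazolidinethione; 17 C8 aldehyde
Product: 22 methyl (2E,6E)-2-[(1R,2R,3R)-3-{[(4R)-4-benzyl-2-thioxo-1,3-thiazolidin-3-yl]carbonyl}-1-(tert-butyldimethylsilyloxy)-2-hydroxyhex-5-en-1-yl]-7-iodo-6-methylhepta-2,6-dienoate (7R,8R,9R; all-syn), via titanium enolate 21 (not isolated)
Conditions: TiCl4 (1.05 equiv), i-Pr2NEt (1.1 equiv), N-methyl-2-pyrrolidone (1 equiv), CH2Cl2, 0 °C; then 17, −78 to −40 °C; aq. NH4Cl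
Reagents that add atoms: none
Why: In this titanium-enolate Evans-syn aldol the (Z)-enolate reacts through a non-chelated Zimmerman–Traxler chair on the face opposite the benzyl group, which sets 7R and 8R, and the auxiliary should override the weak bias of (Z)-enolates toward α-silyloxy aldehydes, so the 8,9-syn relationship follows from the fixed 9R centre.

**Step 12**
Reactants: 22 syn-aldol adduct
Product: 23 O8-triethylsilyl ether of 22 (7R,8R,9R)
Conditions: TESOTf, 2,6-lutidine, CH2Cl2, −78 to 0 °C
Reagents that add atoms: triethylsilyl triflate CC[Si](CC)(CC)OS(=O)(=O)C(F)(F)F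
Why: Silylation with the triflate caps O8 before it can add to the C14 ester, and the more labile triethylsilyl group allows O8 to be unmasked before O9.

**Step 13**
Reactants: 23 bis-silylated thiazolidinethione
Product: 24 methyl (2E,6E)-2-[(1R,2R,3R)-1-(tert-butyldimethylsilyloxy)-3-formyl-2-(triethylsilyloxy)hex-5-en-1-yl]-7-iodo-6-methylhepta-2,6-dienoate (C6 aldehyde; 7R,8R,9R)
Conditions: i-Bu2AlH added until the yellow colour fades, CH2Cl2, −78 °C; aq. potassium sodium tartrate
Reagents that add atoms: none
Why: Direct hydride reduction of the highly activated N-acyl thiazolidinethione to the aldehyde is much faster than ester reduction, and the loss of colour marks the end point.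

**Step 14**
Reactants: 24 C6 aldehyde with (E)-C5 alkenyl iodide
Product: 26 methyl (1E,5E,7R,8S,9R,10R)-10-(tert-butyldimethylsilyloxy)-7-hydroxy-5-methyl-8-(prop-2-enyl)-9-(triethylsilyloxy)cyclodeca-1,5-diene-1-carboxylate (germacrane labels 6R,7S,8R,9R), via alkenylchromium 25 (not isolated)
Conditions: CrCl2 (15 equiv), NiCl2 (1 mol% of the chromium salt), degassed DMSO–THF, syringe-pump addition of 24 to about 0.002 M, rt; then H2O
Reagents that add atoms: none
Why: Zerovalent nickel, formed from NiCl2 by divalent chromium, inserts into the C5–I bond and passes the alkenyl group to trivalent chromium with retention of the (E) geometry, and alkenylchromium 25 then adds 1,2 to the C6 aldehyde. This is the intramolecular Nozaki–Hiyama–Kishi reaction of an alkenyl iodide with an aldehyde, a known way to close medium and large rings. The ten-membered carbocycle closes in the 10-exo-trig mode, favoured over oligomerisation by slow addition at high dilution and by the C1=C10 enoate, which keeps C2 and C9 cis and so pre-folds the chain. The single new stereocentre C6 is controlled by C7: Felkin–Anh attack anti to the bulky C8 branch places the new hydroxyl syn to the allyl arm (6R here), which is the relationship of the trans-fused lactone. The step needs selectivity for the aldehyde and mildness toward C7, and the weakly basic, oxophilic alkenylchromium secures both, since it ignores the enoate, the silyl ethers and the terminal alkene and neither epimerises C7 nor expels the β-silyloxy group.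

**Step 15**
Reactants: 26 ten-membered allylic alcohol
Product: 27 4,5-epoxy alcohol (4R,5R,6S,7S,8R,9R; trans-oxirane on the face of the C6 hydroxyl)
Conditions: VO(acac)2 (0.1 equiv), t-BuOOH (1.5 equiv, decane), CH2Cl2, 0 °C
Reagents that add atoms: tert-butyl hydroperoxide CC(C)(C)OO
Why: In this hydroxyl-directed vanadium-catalysed epoxidation H6 eclipses the alkene to avoid A(1,3) strain with the C4 methyl, so the C6 hydroxyl sits on the outer face of the (E)-alkene and delivers oxygen there to give the threo (4R,5R) epoxy alcohol, while the enoate and the remote terminal alkene react far more slowly.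

**Step 16**
Reactants: 27 epoxy alcohol
Product: 29 6,12-lactol (4R,5R,6S,7S,8R,9R; anomers at C12), via hydroxy aldehyde 28 (not isolated)
Conditions: OsO4 (0.03 equiv), NaIO4 (4 equiv), 2,6-lutidine, dioxane–H2O, rt
Reagents that add atoms: osmium tetroxide O=[Os](=O)(=O)=O; sodium periodate [Na+].[O-]I(=O)(=O)=O
Why: The Lemieux–Johnson cleavage selects the unhindered monosubstituted alkene over the electron-poor trisubstituted enoate, and hydroxy aldehyde 28 is trapped at once by the C6 hydroxyl as the five-membered lactol.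

**Step 17**
Reactants: 29 lactol
Product: 30 trans-fused 6,12-γ-lactone (4R,5R,6S,7S,8R,9R)
Conditions: TEMPO (0.2 equiv), PhI(OAc)2 (1.5 equiv), CH2Cl2, rt
Reagents that add atoms: none
Why: The oxoammonium oxidation of a lactol to the lactone is mild enough for the epoxide and both silyl ethers and leaves C6 and C7 untouched.

**Step 18**
Reactants: 30 γ-lactone
Product: 34 α-methylene-γ-lactone (4R,5R,6S,7S,8R,9R), via lithium enolate 31 (not isolated), via Mannich base 32 (not isolated), via ammonium iodide 33 (not isolated)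
Conditions: LiN(i-Pr)2 (1.2 equiv), THF, −78 °C; Me2N=CH2 iodide, −78 °C to rt; then MeI, MeOH, rt; then aq. NaHCO3, CH2Cl2
Reagents that add atoms: Eschenmoser's salt C=[N+](C)C.[I-]
Why: This is the classical lactone α-methylenation (enolate Mannich reaction, quaternisation, Hofmann-type elimination), and the lactone CH2 is the most accessible acidic site because the γ-hydrogens of the enoate at C2 lie trans to the ester carbonyl, out of reach of the lithium-bound amide.

**Step 19**
Reactants: 34 bis-silylated α-methylene lactone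
Product: 35 8-hydroxy-9-(tert-butyldimethylsilyloxy) α-methylene lactone (4R,5R,6S,7R,8R,9R)
Conditions: PPTS (0.2 equiv), MeOH–CH2Cl2, 0 °C
Reagents that add atoms: none
Why: Acid-catalysed methanolysis removes the triethylsilyl ether far faster than the tert-butyldimethylsilyl ether, and the weak acid should leave the epoxide closed.

**Step 20**
Reactants: 35 8-alcohol
Product: 36 8-methacrylate 9-(tert-butyldimethylsilyl) ether (4R,5R,6S,7S,8R,9R)
Conditions: methacrylic anhydride, Et3N, DMAP, CH2Cl2, rt
Reagents that add atoms: methacrylic anhydride C=C(C)C(=O)OC(=O)C(C)=C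
Why: DMAP-catalysed acyl transfer from the anhydride esterifies the hindered C8 hydroxyl with retention of configuration.

**Step 21**
Reactants: 36 8-methacrylate silyl ether
Product: 37 9-hydroxy 8-methacrylate (4R,5R,6S,7R,8R,9R)
Conditions: HF·pyridine, pyridine, THF, 0 °C to rt (plastic vessel)
Reagents that add atoms: none
Why: Fluoride-mediated desilylation in an acidic, pyridine-buffered medium avoids the free alkoxide that would trigger acyl migration from O8 to O9 or attack on the lactone.

**Step 22**
Reactants: 37 9-alcohol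
Product: 38 CNP0153978.7, methyl (4R,5R,6S,7R,8R,9R)-9-acetoxy-4,5-epoxy-8-(methacryloyloxy)germacra-1(10)E,11(13)-dien-12,6-olid-14-oate
Conditions: Ac2O, pyridine, DMAP (cat.), CH2Cl2, rt
Reagents that add atoms: acetic anhydride CC(=O)OC(C)=O
Why: DMAP-catalysed acetylation of the C9 hydroxyl completes the target with all six stereocentres unchanged.

**Compound list**
1 | pent-4-yn-1-ol | C#CCCCO | starting material
2 | dimethyl{(1E)-5-[(dimethylalumanyl)oxy]-2-methylpent-1-en-1-yl}alumane (not isolated) | C[Al](C)OCCC/C(C)=C/[Al](C)C | intermediate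
3 | (4E)-5-iodo-4-methylpent-4-en-1-ol | OCCC/C(C)=C/I | intermediate
4 | (4E)-5-iodo-4-methylpent-4-enal | O=CCC/C(C)=C/I | intermediate
5 | (4R)-4-benzyl-1,3-oxazolidin-2-one | O=C1N[C@H](Cc2ccccc2)CO1 | starting material
6 | bromoacetyl bromide | BrCC(Br)=O | starting material
7 | lithium salt of 5 (not isolated) | [Li+].O=C1[N-][C@H](Cc2ccccc2)CO1 | intermediate
8 | (4R)-4-benzyl-3-(bromoacetyl)-1,3-oxazolidin-2-one | O=C(CBr)N1[C@H](Cc2ccccc2)COC1=O | intermediate
9 | trimethyl phosphonoacetate | COC(=O)CP(=O)(OC)OC | starting material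
10 | sodium salt of 9 (not isolated) | [Na+].COC(=O)[CH-]P(=O)(OC)OC | intermediate
11 | methyl 4-[(4R)-4-benzyl-2-oxo-1,3-oxazolidin-3-yl]-2-(dimethoxyphosphoryl)-4-oxobutanoate (epimers at the phosphonate carbon) | COC(=O)C(CC(=O)N1[C@H](Cc2ccccc2)COC1=O)P(=O)(OC)OC | intermediate
12 | methyl (2E,6E)-2-{2-[(4R)-4-benzyl-2-oxo-1,3-oxazolidin-3-yl]-2-oxoethyl}-7-iodo-6-methylhepta-2,6-dienoate | COC(=O)/C(CC(=O)N1[C@H](Cc2ccccc2)COC1=O)=C/CC/C(C)=C/I | intermediate
13 | sodium (Z)-enolate of 12 (not isolated) | [Na+].COC(=O)/C(=C/CC/C(C)=C/I)/C=C(\[O-])N1[C@H](Cc2ccccc2)COC1=O | intermediate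
14 | (9R)-α-hydroxy imide | COC(=O)/C(=C/CC/C(C)=C/I)[C@@H](O)C(=O)N1[C@H](Cc2ccccc2)COC1=O | intermediate
15 | (9R)-α-hydroxy Weinreb amide | COC(=O)/C(=C/CC/C(C)=C/I)[C@@H](O)C(=O)N(C)OC | intermediate
16 | (9R)-α-(tert-butyldimethylsilyloxy) Weinreb amide | COC(=O)/C(=C/CC/C(C)=C/I)[C@@H](O[Si](C)(C)C(C)(C)C)C(=O)N(C)OC | intermediate
17 | methyl (2E,6E)-2-[(1R)-1-(tert-butyldimethylsilyloxy)-2-oxoethyl]-7-iodo-6-methylhepta-2,6-dienoate | COC(=O)/C(=C/CC/C(C)=C/I)[C@@H](O[Si](C)(C)C(C)(C)C)C=O | intermediate
18 | (4R)-4-benzyl-1,3-thiazolidine-2-thione | S=C1N[C@H](Cc2ccccc2)CS1 | starting material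
19 | pent-4-enoyl chloride | C=CCCC(Cl)=O | starting material
20 | 1-[(4R)-4-benzyl-2-thioxo-1,3-thiazolidin-3-yl]pent-4-en-1-one | C=CCCC(=O)N1[C@H](Cc2ccccc2)CSC1=S | intermediate
21 | trichlorotitanium (Z)-enolate of 20 (not isolated) | C=CC/C=C(\O[Ti](Cl)(Cl)Cl)N1[C@H](Cc2ccccc2)CSC1=S | intermediate
22 | syn-aldol adduct (7R,8R,9R) | O=C(N1[C@H](Cc2ccccc2)CSC1=S)[C@H](CC=C)[C@@H](O)[C@H](O[Si](C)(C)C(C)(C)C)/C(C(=O)OC)=C\CC/C(C)=C/I | intermediate
23 | O8-triethylsilyl ether of 22 | O=C(N1[C@H](Cc2ccccc2)CSC1=S)[C@H](CC=C)[C@@H](O[Si](CC)(CC)CC)[C@H](O[Si](C)(C)C(C)(C)C)/C(C(=O)OC)=C\CC/C(C)=C/I | intermediate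
24 | C6 aldehyde with (E)-C5 alkenyl iodide (7R,8R,9R) | O=C[C@H](CC=C)[C@@H](O[Si](CC)(CC)CC)[C@H](O[Si](C)(C)C(C)(C)C)/C(C(=O)OC)=C\CC/C(C)=C/I | intermediate
25 | (E)-alkenylchromium dichloride from 24, solvent ligands omitted (not isolated) | O=C[C@H](CC=C)[C@@H](O[Si](CC)(CC)CC)[C@H](O[Si](C)(C)C(C)(C)C)/C(C(=O)OC)=C\CC/C(C)=C/[Cr](Cl)Cl | intermediate
26 | ten-membered 6-hydroxy-1(10),4-diene (6R,7S,8R,9R) | CC[Si](CC)(CC)O[C@@H]1[C@@H](CC=C)[C@H](O)/C=C(C)/CC/C=C(/C(=O)OC)[C@H]1O[Si](C)(C)C(C)(C)C | intermediate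
27 | 4,5-epoxy 6-alcohol (4R,5R,6S,7S,8R,9R) | CC[Si](CC)(CC)O[C@@H]1[C@@H](CC=C)[C@H](O)[C@H]2O[C@]2(C)CC/C=C(/C(=O)OC)[C@H]1O[Si](C)(C)C(C)(C)C | intermediate
28 | 6-hydroxy C12 aldehyde (not isolated) | CC[Si](CC)(CC)O[C@@H]1[C@@H](CC=O)[C@H](O)[C@H]2O[C@]2(C)CC/C=C(/C(=O)OC)[C@H]1O[Si](C)(C)C(C)(C)C | intermediate
29 | 6,12-lactol (anomers at C12) | CC[Si](CC)(CC)O[C@@H]1[C@H]2CC(O)O[C@@H]2[C@H]2O[C@]2(C)CC/C=C(/C(=O)OC)[C@H]1O[Si](C)(C)C(C)(C)C | intermediate
30 | trans-fused 6,12-γ-lactone | CC[Si](CC)(CC)O[C@@H]1[C@H]2CC(=O)O[C@@H]2[C@H]2O[C@]2(C)CC/C=C(/C(=O)OC)[C@H]1O[Si](C)(C)C(C)(C)C | intermediate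
31 | lithium enolate of 30 (not isolated) | [Li+].CC[Si](CC)(CC)O[C@@H]1[C@H]2C=C([O-])O[C@@H]2[C@H]2O[C@]2(C)CC/C=C(/C(=O)OC)[C@H]1O[Si](C)(C)C(C)(C)C | intermediate
32 | 11-(dimethylaminomethyl) lactone, C11 epimers (not isolated) | CC[Si](CC)(CC)O[C@@H]1[C@H]2C(CN(C)C)C(=O)O[C@@H]2[C@H]2O[C@]2(C)CC/C=C(/C(=O)OC)[C@H]1O[Si](C)(C)C(C)(C)C | intermediate
33 | 11-(trimethylammoniomethyl) lactone iodide, C11 epimers (not isolated) | [I-].CC[Si](CC)(CC)O[C@@H]1[C@H]2C(C[N+](C)(C)C)C(=O)O[C@@H]2[C@H]2O[C@]2(C)CC/C=C(/C(=O)OC)[C@H]1O[Si](C)(C)C(C)(C)C | intermediate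
34 | bis-silylated α-methylene-γ-lactone | CC[Si](CC)(CC)O[C@@H]1[C@H]2C(=C)C(=O)O[C@@H]2[C@H]2O[C@]2(C)CC/C=C(/C(=O)OC)[C@H]1O[Si](C)(C)C(C)(C)C | intermediate
35 | 8-hydroxy 9-silyl ether | O[C@@H]1[C@H]2C(=C)C(=O)O[C@@H]2[C@H]2O[C@]2(C)CC/C=C(/C(=O)OC)[C@H]1O[Si](C)(C)C(C)(C)C | intermediate
36 | 8-methacrylate 9-silyl ether | C=C(C)C(=O)O[C@@H]1[C@H]2C(=C)C(=O)O[C@@H]2[C@H]2O[C@]2(C)CC/C=C(/C(=O)OC)[C@H]1O[Si](C)(C)C(C)(C)C | intermediate
37 | 8-methacrylate 9-alcohol | C=C(C)C(=O)O[C@@H]1[C@H]2C(=C)C(=O)O[C@@H]2[C@H]2O[C@]2(C)CC/C=C(/C(=O)OC)[C@H]1O | intermediate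
38 | CNP0153978.7 | C=C(C)C(=O)O[C@@H]1[C@H]2C(=C)C(=O)O[C@@H]2[C@H]2O[C@]2(C)CC/C=C(/C(=O)OC)[C@H]1OC(C)=O | target

**Totals**
Total step count: 22.
Longest linear sequence: 19 (steps 1, 2, 5–9 and 11–22).

**The three steps most likely to fail**

Step 14. Oligomerisation may compete with closure of the strained ring. The greater danger is poor facial selectivity at the aldehyde, if the ring-forming transition state overrides the Felkin–Anh preference. The fallback sets out from 24 and moves the control of C6 from the addition to a stereospecific substitution. The cyclisation would then give mainly the 6-epimeric allylic alcohol F1, which is separated. F1 is subjected to a Mitsunobu inversion (4-nitrobenzoic acid, PPh3, diisopropyl azodicarboxylate, toluene, 0 °C to rt). SN2′ attack is disfavoured because C4 is fully substituted, so the product should be the inverted 4-nitrobenzoate F2. Methanolysis of F2 (K2CO3, MeOH, 0 °C) leaves the methyl ester unchanged and returns to the route at 26.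

Step 18. The amide base may also deprotonate C2 of the enoate. Alternatively, the lactone enolate may attack the C1=C10 enoate across the ring (Michael or Claisen mode) before it meets the iminium salt. The fallback sets out from lactol 29 and installs C13 at the aldehyde oxidation level without strong base. An amine-catalysed Mannich condensation and elimination is run on the open form of the lactol (aqueous formaldehyde, pyrrolidine, propionic acid, i-PrOH, 45 °C). This gives the α-methylene lactol F3. Oxidation of this allylic lactol with MnO2 in CH2Cl2 returns to the route at 34.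

Step 9. Hydride may also reduce the enoate. The α-silyloxy β,γ-unsaturated aldehyde may lose configuration at C9 or suffer alkene migration during a slow work-up. The fallback sets out from 14 and replaces the partial reduction by full reduction followed by oxidation. Silylation (TBSOTf, 2,6-lutidine) gives the silylated imide F4. LiBH4 with one equivalent of MeOH in Et2O at 0 °C reduces the imide selectively to the primary alcohol F5. This alcohol is oxidised at once with Dess–Martin periodinane and NaHCO3, before it can lactonise onto C14, and the route is rejoined at 17.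

**Further compounds**
F1 | step 14 | 6-epimer of 26 | CC[Si](CC)(CC)O[C@@H]1[C@@H](CC=C)[C@@H](O)/C=C(C)/CC/C=C(/C(=O)OC)[C@H]1O[Si](C)(C)C(C)(C)C
F2 | step 14 | 6-O-(4-nitrobenzoate) with the C6 configuration of 26 | CC[Si](CC)(CC)O[C@@H]1[C@@H](CC=C)[C@H](OC(=O)c2ccc(cc2)[N+](=O)[O-])/C=C(C)/CC/C=C(/C(=O)OC)[C@H]1O[Si](C)(C)C(C)(C)C
F3 | step 18 | α-methylene 6,12-lactol (anomers at C12) | CC[Si](CC)(CC)O[C@@H]1[C@H]2C(=C)C(O)O[C@@H]2[C@H]2O[C@]2(C)CC/C=C(/C(=O)OC)[C@H]1O[Si](C)(C)C(C)(C)C
F4 | step 9 | (9R)-α-(tert-butyldimethylsilyloxy) imide | COC(=O)/C(=C/CC/C(C)=C/I)[C@@H](O[Si](C)(C)C(C)(C)C)C(=O)N1[C@H](Cc2ccccc2)COC1=O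
F5 | step 9 | methyl (2E,6E)-2-[(1R)-1-(tert-butyldimethylsilyloxy)-2-hydroxyethyl]-7-iodo-6-methylhepta-2,6-dienoate | COC(=O)/C(=C/CC/C(C)=C/I)[C@@H](O[Si](C)(C)C(C)(C)C)CO
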